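The target is cut at its two ester C–O bonds into (2E,6E)-2,6-dimethylocta-2,6-dienedioic acid and two identical amino alcohols, and each amino alcohol is traced to one bicyclic enone. The feature used is the oxygen-bearing carbon C6, flanked by C5 and C7 in a cyclopentane fused to the piperidine through C4a–C7a: an alkyne (C5, C4a), an alkene (C7a, C7) and CO (C6) joined at cobalt. One intramolecular Pauson–Khand reaction of an acyclic carbamate-tethered 1,7-enyne, methyl N-crotyl-N-(2-methylbut-3-ynyl)carbamate with the propargylic methyl carbon as its only stereocentre, closes both rings, makes three C–C bonds and sets C7 and C7a.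

Key step: step 5

Remark on the chemistry: each amino alcohol unit of the target is (4R,4aS,6R,7S,7aR) and both chain alkenes are E. The C4 centre is bought as (R)-3-bromo-2-methylpropan-1-ol (a Roche-ester-derived bromohydrin, assumed available as a catalogue item), and the crotyl group as (E)-but-2-en-1-amine hydrochloride, assumed purchasable and geometrically pure, because the alkene geometry becomes the C7 configuration.

Step 1
Reactants: 1 (R)-3-bromo-2-methylpropan-1-ol; 2 (E)-but-2-en-1-amine hydrochloride (3 equiv)
Product: 3 (S)-3-[(E)-but-2-enylamino]-2-methylpropan-1-ol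
Conditions: K2CO3, NaI (cat.), MeCN, 70 °C, sealed vessel
Reagents that add atoms: none
Why: SN2 N-alkylation of a primary amine at the primary bromide, with excess amine to suppress dialkylation; the stereocentre is one carbon away and is not touched.

Step 2
Reactants: 3 (S)-3-[(E)-but-2-enylamino]-2-methylpropan-1-ol; 4 methyl chloroformate
Product: 5 methyl N-[(E)-but-2-enyl]-N-[(S)-3-hydroxy-2-methylpropyl]carbamate
Conditions: NaHCO3, CH2Cl2/H2O, 0 °C
Reagents that add atoms: none
Why: Schotten–Baumann N-acylation, in which the secondary amine should outcompete the primary alcohol for the chloroformate; the carbamate later becomes the N-methyl group.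

Step 3
Reactants: 5 methyl N-[(E)-but-2-enyl]-N-[(S)-3-hydroxy-2-methylpropyl]carbamate
Product: 6 methyl N-[(E)-but-2-enyl]-N-[(S)-2-methyl-3-oxopropyl]carbamate
Conditions: Dess–Martin periodinane, NaHCO3, CH2Cl2, 0 °C → rt; crude aldehyde used at once
Reagents that add atoms: none
Why: Dess–Martin oxidation of the primary alcohol under buffered, non-basic conditions that should leave the α-methyl stereocentre of the aldehyde intact.

Step 4
Reactants: 6 methyl N-[(E)-but-2-enyl]-N-[(S)-2-methyl-3-oxopropyl]carbamate
Product: 7 methyl N-[(E)-but-2-enyl]-N-[(R)-2-methylbut-3-ynyl]carbamate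
Conditions: dimethyl (1-diazo-2-oxopropyl)phosphonate, K2CO3, MeOH, 0 °C → rt
Reagents that add atoms: dimethyl (1-diazo-2-oxopropyl)phosphonate CC(=O)C(=[N+]=[N-])P(=O)(OC)OC
Why: Seyferth–Gilbert homologation in its Ohira–Bestmann form, in which the diazomethylphosphonate anion made in situ adds to the aldehyde and loss of phosphate and N2 with a 1,2-hydrogen shift gives the terminal alkyne; the mild carbonate conditions at low temperature are chosen so that the future C4 centre is kept.

Step 5
Reactants: 7 methyl N-[(E)-but-2-enyl]-N-[(R)-2-methylbut-3-ynyl]carbamate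
Product: 9 methyl (4R,7S,7aS)-4,7-dimethyl-6-oxo-1,3,4,6,7,7a-hexahydro-2H-cyclopenta[c]pyridine-2-carboxylate, via hexacarbonyldicobalt alkyne complex 8 (not isolated)
Conditions: Co2(CO)8 (1.1 equiv), CH2Cl2, rt; then NMO (8 equiv), 0 °C → rt (warming to 40 °C if slow)
Reagents that add atoms: dicobalt octacarbonyl O=C=[Co](=C=O)(=C=O)(=C=O)[Co](=C=O)(=C=O)(=C=O)=C=O (one CO becomes C6=O)
Why: The alkyne is bound as its μ-alkyne Co2(CO)6 complex 8, the N-oxide removes one CO as CO2 to open a site for the tethered alkene, the alkene inserts into the Co–C bond of the internal alkyne carbon (C4a–C7a), and CO insertion at C7 followed by reductive elimination to C5 completes the enone (C7–C6 and C6–C5). The closest known reaction type is the intramolecular Pauson–Khand [2+2+1] reaction of heteroatom-tethered 1,7-enynes. The piperidine closes in the insertion step as a six-membered exo closure onto the inner alkene carbon, giving a fused cobaltacycle, and the cyclopentenone closes around the metal by carbonyl insertion and reductive elimination. C7 is fixed relative to C7a by suprafacial addition across the (E)-alkene, so its methyl should end trans to C1; C7a is fixed relative to C4 by a chair-like insertion transition state with the C4 methyl pseudo-equatorial, which puts H4 and H7a on the same face. The step therefore needs π-facial selectivity of the alkene with respect to C4 (regiochemistry is fixed by the tether), and this should be secured by the propargylic methyl next to the bulky cobalt cluster together with the planar, non-coordinating carbamate nitrogen in the forming ring.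

Step 6
Reactants: 9 methyl (4R,7S,7aS)-4,7-dimethyl-6-oxo-1,3,4,6,7,7a-hexahydro-2H-cyclopenta[c]pyridine-2-carboxylate
Product: 10 methyl (4R,4aS,7S,7aR)-4,7-dimethyl-6-oxooctahydro-2H-cyclopenta[c]pyridine-2-carboxylate
Conditions: H2 (1 atm), 10% Pd/C, EtOAc, rt
Reagents that add atoms: none
Why: Heterogeneous hydrogenation of the enone C4a=C5 should deliver hydrogen to the face that carries H7a, because the other face is covered by the piperidine carbons and the C4 methyl, so the new H4a is cis to H7a (cis ring fusion).

Step 7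
Reactants: 10 methyl (4R,4aS,7S,7aR)-4,7-dimethyl-6-oxooctahydro-2H-cyclopenta[c]pyridine-2-carboxylate
Product: 12 (4R,4aS,6S,7S,7aR)-2,4,7-trimethyloctahydro-1H-cyclopenta[c]pyridin-6-ol (6-epi-incarvilline), via carbamate alcohol 11 (not isolated)
Conditions: LiAlH4 (5 equiv), THF, −78 → 0 °C, then reflux; Fieser work-up
Reagents that add atoms: none
Why: Hydride reduction of the ketone should take place from the outer convex face of the cis-fused bicycle (the face of H4a and H7a; the concave face is screened by the piperidine ring), leaving the hydroxyl trans to the C7 methyl (6S), and at reflux the same reagent effects the carbamate-to-N-methyl reduction.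

Step 8
Reactants: 13 geranyl acetate
Product: 15 (2E,6E)-8-hydroxy-3,7-dimethylocta-2,6-dienyl acetate, via 8-oxogeranyl acetate 14 (not isolated)
Conditions: SeO2 (0.3 equiv), t-BuOOH (3 equiv), salicylic acid (cat.), CH2Cl2, rt; then NaBH4, MeOH, 0 °C
Reagents that add atoms: tert-butyl hydroperoxide CC(C)(C)OO (oxygen source, relayed by catalytic selenium dioxide O=[Se]=O)
Why: Catalytic selenium dioxide allylic oxidation (ene reaction, then [2,3]-sigmatropic shift) should hydroxylate the (E)-methyl of the electron-rich terminal alkene, the other alkene being deactivated by the allylic acetate, and the borohydride treatment returns over-oxidised aldehyde 14 to the alcohol.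

Step 9
Reactants: 15 (2E,6E)-8-hydroxy-3,7-dimethylocta-2,6-dienyl acetate
Product: 16 (2E,6E)-2,6-dimethylocta-2,6-diene-1,8-diol
Conditions: K2CO3 (cat.), MeOH, rt
Reagents that add atoms: none
Why: Base-catalysed transesterification with methanol removes the acetate and leaves both alkenes untouched.

Step 10
Reactants: 16 (2E,6E)-2,6-dimethylocta-2,6-diene-1,8-diol
Product: 17 (2E,6E)-2,6-dimethylocta-2,6-dienedial
Conditions: activated MnO2 (excess), CH2Cl2, rt
Reagents that add atoms: none
Why: Manganese dioxide oxidation is selective for allylic alcohols and should give both conjugated aldehydes without double-bond isomerisation.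

Step 11
Reactants: 17 (2E,6E)-2,6-dimethylocta-2,6-dienedial
Product: 18 (2E,6E)-2,6-dimethylocta-2,6-dienedioic acid
Conditions: NaClO2, NaH2PO4, 2-methylbut-2-ene, t-BuOH/H2O, 0 °C → rt
Reagents that add atoms: sodium chlorite [Na+].[O-]Cl=O
Why: Pinnick oxidation converts both enals into the acids, with 2-methylbut-2-ene scavenging hypochlorous acid so that the trisubstituted alkenes keep their E geometry.

Step 12
Reactants: 18 (2E,6E)-2,6-dimethylocta-2,6-dienedioic acid (1.0 equiv); 12 (4R,4aS,6S,7S,7aR)-2,4,7-trimethyloctahydro-1H-cyclopenta[c]pyridin-6-ol (2.3 equiv)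
Product: 21 bis[(4R,4aS,6R,7S,7aR)-2,4,7-trimethyloctahydro-1H-cyclopenta[c]pyridin-6-yl] (2E,6E)-2,6-dimethylocta-2,6-dienedioate (target), via mono-ester at the C8 carboxyl 19 (not isolated), via mono-ester at the C1 carboxyl 20 (not isolated)
Conditions: PPh3 (3 equiv), DIAD (3 equiv), THF, 0 °C → rt
Reagents that add atoms: none
Why: Double Mitsunobu esterification, in which each C6 hydroxyl is activated as its alkoxyphosphonium ion and displaced by carboxylate from the open convex face with SN2 inversion (6S → 6R), placing the ester oxygen cis to the C7 methyl as the target requires.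

Compound list

1 | (R)-3-bromo-2-methylpropan-1-ol | C[C@H](CO)CBr | starting material
2 | (E)-but-2-en-1-amine hydrochloride | C/C=C/CN.Cl | starting material
3 | (S)-3-[(E)-but-2-enylamino]-2-methylpropan-1-ol | C/C=C/CNC[C@@H](CO)C | intermediate
4 | methyl chloroformate | COC(=O)Cl | starting material
5 | methyl N-[(E)-but-2-enyl]-N-[(S)-3-hydroxy-2-methylpropyl]carbamate | C/C=C/CN(C(=O)OC)C[C@@H](CO)C | intermediate
6 | methyl N-[(E)-but-2-enyl]-N-[(S)-2-methyl-3-oxopropyl]carbamate | C/C=C/CN(C(=O)OC)C[C@@H](C=O)C | intermediate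
7 | methyl N-[(E)-but-2-enyl]-N-[(R)-2-methylbut-3-ynyl]carbamate | C/C=C/CN(C(=O)OC)C[C@@H](C#C)C | intermediate
8 | μ-alkyne hexacarbonyldicobalt complex of 7 (both alkyne carbons bridge the Co–Co bond) | C/C=C/CN(C(=O)OC)C[C@H](C)C12C3[Co]1(=C=O)(=C=O)(=C=O)[Co]23(=C=O)(=C=O)=C=O | intermediate
9 | methyl (4R,7S,7aS)-4,7-dimethyl-6-oxo-1,3,4,6,7,7a-hexahydro-2H-cyclopenta[c]pyridine-2-carboxylate | O=C1C=C2[C@@H](CN(C(=O)OC)C[C@@H]2C)[C@@H]1C | intermediate
10 | methyl (4R,4aS,7S,7aR)-4,7-dimethyl-6-oxooctahydro-2H-cyclopenta[c]pyridine-2-carboxylate | O=C1C[C@@H]2[C@@H](CN(C(=O)OC)C[C@@H]2C)[C@@H]1C | intermediate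
11 | methyl (4R,4aS,6S,7S,7aR)-6-hydroxy-4,7-dimethyloctahydro-2H-cyclopenta[c]pyridine-2-carboxylate | O[C@H]1C[C@@H]2[C@@H](CN(C(=O)OC)C[C@@H]2C)[C@@H]1C | intermediate
12 | (4R,4aS,6S,7S,7aR)-2,4,7-trimethyloctahydro-1H-cyclopenta[c]pyridin-6-ol (6-epi-incarvilline) | O[C@H]1C[C@@H]2[C@@H](CN(C)C[C@@H]2C)[C@@H]1C | intermediate
13 | geranyl acetate | CC(C)=CCC/C(C)=C/COC(C)=O | starting material
14 | (2E,6E)-3,7-dimethyl-8-oxoocta-2,6-dienyl acetate (8-oxogeranyl acetate) | C/C(=C\COC(C)=O)CC/C=C(\C)C=O | intermediate
15 | (2E,6E)-8-hydroxy-3,7-dimethylocta-2,6-dienyl acetate | C/C(=C\COC(C)=O)CC/C=C(\C)CO | intermediate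
16 | (2E,6E)-2,6-dimethylocta-2,6-diene-1,8-diol | C/C(=C\CO)CC/C=C(\C)CO | intermediate
17 | (2E,6E)-2,6-dimethylocta-2,6-dienedial | C/C(=C\C=O)CC/C=C(\C)C=O | intermediate
18 | (2E,6E)-2,6-dimethylocta-2,6-dienedioic acid | C/C(=C\C(=O)O)CC/C=C(\C)C(=O)O | intermediate
19 | (2E,6E)-2,6-dimethyl-8-oxo-8-[(4R,4aS,6R,7S,7aR)-2,4,7-trimethyloctahydro-1H-cyclopenta[c]pyridin-6-yl]oxyocta-2,6-dienoic acid | C/C(=C\C(=O)O[C@@H]1C[C@@H]2[C@@H](CN(C)C[C@@H]2C)[C@@H]1C)CC/C=C(\C)C(=O)O | intermediate
20 | (2E,6E)-3,7-dimethyl-8-oxo-8-[(4R,4aS,6R,7S,7aR)-2,4,7-trimethyloctahydro-1H-cyclopenta[c]pyridin-6-yl]oxyocta-2,6-dienoic acid | C/C(=C\C(=O)O)CC/C=C(\C)C(=O)O[C@@H]1C[C@@H]2[C@@H](CN(C)C[C@@H]2C)[C@@H]1C | intermediate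
21 | bis[(4R,4aS,6R,7S,7aR)-2,4,7-trimethyloctahydro-1H-cyclopenta[c]pyridin-6-yl] (2E,6E)-2,6-dimethylocta-2,6-dienedioate | C/C(=C\C(=O)O[C@@H]1C[C@@H]2[C@@H](CN(C)C[C@@H]2C)[C@@H]1C)CC/C=C(\C)C(=O)O[C@@H]1C[C@@H]2[C@@H](CN(C)C[C@@H]2C)[C@@H]1C | target

Total step count: 12. Longest linear sequence: 8 steps (steps 1–7, then step 12); the diacid branch is 4 steps (steps 8–11) before the coupling.

Steps most likely to fail

Step 5. The 1,2-disubstituted crotyl alkene may insert too slowly into the cobalt–alkyne complex, so that decomplexation and alkyne oligomerisation outrun cyclisation, and a long reaction time would also weaken the relay from C4 to C7a. The fallback takes the C7 methyl out of the cyclisation and sets out from 1. Alkylation of allylamine (neat excess, K2CO3) with 1 should give (S)-3-(allylamino)-2-methylpropan-1-ol F1. Acylation with 4 gives methyl N-allyl-N-[(S)-3-hydroxy-2-methylpropyl]carbamate F2, and Dess–Martin oxidation gives methyl N-allyl-N-[(S)-2-methyl-3-oxopropyl]carbamate F3. Ohira–Bestmann homologation gives methyl N-allyl-N-[(R)-2-methylbut-3-ynyl]carbamate F4. Its monosubstituted alkene should cyclise readily under the step 5 conditions, through the hexacarbonyldicobalt complex of F4 F5, to methyl (4R,7aS)-4-methyl-6-oxo-1,3,4,6,7,7a-hexahydro-2H-cyclopenta[c]pyridine-2-carboxylate F6. Kinetic α′-enolisation at C7 (LDA, THF, −78 °C) and methylation with MeI, which should enter anti to the C1 branch on C7a, comes back to the route at 9.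

Step 12. The hindered C6 alkoxyphosphonium ion may lose a proton to give an alkene instead of being displaced, and the coupling may stall at the mono-esters because the second activation must occur on a molecule that already carries a basic amine and a free acid. The fallback separates inversion from coupling and sets out from 12. Mitsunobu reaction with excess 4-nitrobenzoic acid (PPh3, DIAD, THF) should give the inverted (4R,4aS,6R,7S,7aR)-2,4,7-trimethyloctahydro-1H-cyclopenta[c]pyridin-6-yl 4-nitrobenzoate F7. Methanolysis (K2CO3, MeOH) gives (4R,4aS,6R,7S,7aR)-2,4,7-trimethyloctahydro-1H-cyclopenta[c]pyridin-6-ol F8. Carbodiimide esterification of 18 with two equivalents of F8 (EDC·HCl, DMAP, CH2Cl2) proceeds with retention at C6 and comes back to the route at 21. The same retention coupling would also serve if hydride addition in step 7 were to favour the 6R alcohol.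

Step 4. The aldehyde may enolise in basic methanol before the phosphonate adds, which would erode the configuration at the future C4 or eliminate the β-carbamate. The fallback forms the new carbon under neutral conditions and sets out from 6. Dibromo-olefination (CBr4, PPh3, Zn, CH2Cl2, 0 °C; first stage of a Corey–Fuchs homologation) should give methyl N-[(E)-but-2-enyl]-N-[(R)-4,4-dibromo-2-methylbut-3-enyl]carbamate F9. Treatment with n-BuLi (2.1 equiv, THF, −78 °C), where bromine–lithium exchange and 1,2-shift should be faster than attack at the carbamate, followed by aqueous NH4Cl, comes back to the route at 7.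

Further compounds

F1 | step 5 | (S)-3-(allylamino)-2-methylpropan-1-ol | C=CCNC[C@@H](CO)C
F2 | step 5 | methyl N-allyl-N-[(S)-3-hydroxy-2-methylpropyl]carbamate | C=CCN(C(=O)OC)C[C@@H](CO)C
F3 | step 5 | methyl N-allyl-N-[(S)-2-methyl-3-oxopropyl]carbamate | C=CCN(C(=O)OC)C[C@@H](C=O)C
F4 | step 5 | methyl N-allyl-N-[(R)-2-methylbut-3-ynyl]carbamate | C=CCN(C(=O)OC)C[C@@H](C#C)C
F5 | step 5 | hexacarbonyldicobalt complex of F4 | C=CCN(C(=O)OC)C[C@H](C)C12C3[Co]1(=C=O)(=C=O)(=C=O)[Co]23(=C=O)(=C=O)=C=O
F6 | step 5 | methyl (4R,7aS)-4-methyl-6-oxo-1,3,4,6,7,7a-hexahydro-2H-cyclopenta[c]pyridine-2-carboxylate | O=C1C=C2[C@@H](CN(C(=O)OC)C[C@@H]2C)C1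
F7 | step 12 | (4R,4aS,6R,7S,7aR)-2,4,7-trimethyloctahydro-1H-cyclopenta[c]pyridin-6-yl 4-nitrobenzoate | O=C(O[C@@H]1C[C@@H]2[C@@H](CN(C)C[C@@H]2C)[C@@H]1C)c1ccc(cc1)[N+](=O)[O-]
F8 | step 12 | (4R,4aS,6R,7S,7aR)-2,4,7-trimethyloctahydro-1H-cyclopenta[c]pyridin-6-ol (incarvilline) | O[C@@H]1C[C@@H]2[C@@H](CN(C)C[C@@H]2C)[C@@H]1C
F9 | step 4 | methyl N-[(E)-but-2-enyl]-N-[(R)-4,4-dibromo-2-methylbut-3-enyl]carbamate | C/C=C/CN(C(=O)OC)C[C@@H](C=C(Br)Br)C
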